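**Plan**

- Retrosynthesis: the 7-OH is masked as a silyl ether and the C4 ketone is traced back to a C4 methoxy group. Ring C is then cut at O1–C2 and C3–C4.
- This cut is possible because ring C divides into the four-atom unit O1–C8a–C4a–C4 and the two-carbon unit C2–C3. The first is a salicylaldehyde-derived ortho-quinone methide whose methide carbon C4 is stabilized by the C7 oxygen para to C4a. The second is the vinyl group of 4-geranyloxystyrene, whose 4'-alkoxy group directs its benzylic carbon to O1.
- Forward: ring A comes from 2,4-dihydroxybenzaldehyde (4-O-silylation), ring B from 4-hydroxybenzaldehyde (geranylation, Wittig methylenation). Ring C is the only ring made, in one catalytic asymmetric oxa-[4+2] step that joins both fragments with trimethyl orthoformate.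
- End game: OMe-to-OH exchange at C4, oxidation to the chromanone, desilylation.
- Stereochemistry: the single stereocentre C2 (S) is set in the cycloaddition by a chiral N-triflylphosphoramide. C4 is transient and is erased by oxidation. The E-alkene comes unchanged from geranyl bromide.

Key step: step 4

The catalyst is defined as the enantiomer that delivers the (2S,4S) adduct. Flavanone numbering (O1, C2, C3, C4, C4a, C5–C8, C8a, primed positions for ring B) is used throughout.

**Route**

Step 1
Reactants: 1 2,4-dihydroxybenzaldehyde
Product: 2 2-hydroxy-4-(triisopropylsilyloxy)benzaldehyde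
Conditions: TIPSCl (1.05 equiv), imidazole (2 equiv), CH2Cl2, 0 °C to rt
Reagents that add atoms: triisopropylsilyl chloride, CC(C)[Si](Cl)(C(C)C)C(C)C
Why: Silylation of a phenol is selective for the 4-OH, because the 2-OH is tied up in a hydrogen bond to the formyl oxygen and is the more hindered, less nucleophilic site; no stereocentre is formed.

Step 2
Reactants: 3 4-hydroxybenzaldehyde; 4 geranyl bromide
Product: 5 4-(geranyloxy)benzaldehyde
Conditions: K2CO3, acetone, reflux
Reagents that add atoms: none
Why: Williamson ether synthesis, in which the phenoxide displaces the primary allylic bromide by SN2 and the E geometry of the geranyl unit is carried over unchanged.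

Step 3
Reactants: 5 4-(geranyloxy)benzaldehyde
Product: 6 1-(geranyloxy)-4-vinylbenzene
Conditions: Ph3PCH3Br, KOtBu, THF, 0 °C to rt
Reagents that add atoms: methyltriphenylphosphonium bromide, C[P+](c1ccccc1)(c1ccccc1)c1ccccc1.[Br-]
Why: Wittig methylenation of an aromatic aldehyde with the non-stabilized ylide gives the terminal styrene under basic conditions that leave the allyl aryl ether untouched.

Step 4
Reactants: 2 2-hydroxy-4-(triisopropylsilyloxy)benzaldehyde; 6 1-(geranyloxy)-4-vinylbenzene; 7 trimethyl orthoformate
Product: 10 (2S,4S)-2-[4-(geranyloxy)phenyl]-4-methoxy-7-(triisopropylsilyloxy)chroman (2,4-cis), via salicylaldehyde dimethyl acetal 8 (not isolated), via methoxy ortho-quinone methide 9 (not isolated)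
Conditions: 2, HC(OMe)3 (1.1 equiv), 3,3'-bis(2,4,6-triisopropylphenyl)-1,1'-binaphthalene-2,2'-diyl N-(trifluoromethylsulfonyl)phosphoramidate [(ArO)2P(O)NHSO2CF3, 5 mol %, its enantiomer chosen for the (2S,4S) product], toluene, rt; then 5 Å molecular sieves, −60 °C, slow addition of 6 (1.2 equiv)
Reagents that add atoms: none
Why: Proposed new method: the chiral acid first catalyses acetalization of 2 by 7 to 8 and then ionizes 8 to the O-methyl oxocarbenium ion, which is quinone methide 9 protonated on oxygen and is stabilized by the silyloxy group para to the methide carbon; the CH2 terminus of 6 adds to that carbon (C3–C4) and the 4-alkoxybenzylic cation so formed is captured by the phenolic oxygen (O1–C2) within the contact ion pair, an asynchronous inverse-electron-demand oxa-[4+2] cycloaddition. The closest known reaction types are the achiral acid-promoted union of salicylaldehydes, trimethyl orthoformate and styrenes to cis-4-alkoxy-2-arylchromans and the chiral phosphoric acid-catalysed oxa-[4+2] additions of in situ ortho-quinone methides to electron-rich vinylarenes, so only the enantioselective form on an acetal-derived methide is new. Ring C closes intermolecularly as the six-membered ring of the [4+2] event, the C–C bond leading and the C–O bond completing it through a half-chair in which the aryl and methoxy groups are both pseudo-equatorial, which gives the 2,4-cis adduct. The phosphoramide anion, held to the substrate by the phenolic O–H hydrogen bond, screens one face of the oxocarbenium carbon with a 3,3'-aryl group and so sets C4 (S), and the fast cis-selective collapse inside the same ion pair transfers this to C2 (S), the centre that survives to the target. Regiochemistry is fixed by polarity (methide carbon to styrene CH2), chemoselectivity by the much higher nucleophilicity of the 4-alkoxystyrene compared with the trisubstituted geranyl alkenes, and the low temperature, low acid loading, near-stoichiometric orthoformate and slow addition of 6 are meant to suppress styrene oligomerization, capture of the styrene by dimethoxycarbenium ion and ionization of the geranyl ether or of the product C2–O bond.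

Step 5
Reactants: 10 (2S,4S)-2-[4-(geranyloxy)phenyl]-4-methoxy-7-(triisopropylsilyloxy)chroman
Product: 11 (2S)-2-[4-(geranyloxy)phenyl]-7-(triisopropylsilyloxy)chroman-4-ol (mixture of C4 epimers)
Conditions: PPTS (0.2 equiv), THF/H2O (4:1), high dilution, 40 °C
Reagents that add atoms: water, O
Why: Acid-catalysed SN1 solvolysis exchanges OMe for OH at C4, because the C4 cation is stabilized by O1 (ortho) and the 7-silyloxy group (para) and the large excess of water drives the equilibrium; C2 is not touched and the C4 epimer mixture is of no consequence.

Step 6
Reactants: 11 (2S)-2-[4-(geranyloxy)phenyl]-7-(triisopropylsilyloxy)chroman-4-ol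
Product: 12 (2S)-2-[4-(geranyloxy)phenyl]-7-(triisopropylsilyloxy)chroman-4-one
Conditions: activated MnO2 (excess), CH2Cl2, rt
Reagents that add atoms: none
Why: MnO2 oxidation of an electron-rich benzylic alcohol should convert both C4 epimers into the one ketone under neutral heterogeneous conditions that spare the geranyl alkenes, the aryl silyl ether and the C2 centre.

Step 7
Reactants: 12 (2S)-2-[4-(geranyloxy)phenyl]-7-(triisopropylsilyloxy)chroman-4-one
Product: 13 (2S)-2-[4-(geranyloxy)phenyl]-7-hydroxychroman-4-one (CNP0302343.1)
Conditions: TBAF (1.1 equiv), AcOH (1.2 equiv), THF, 0 °C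
Reagents that add atoms: none
Why: Fluoride-mediated desilylation cleaves the aryl silyl ether para to the carbonyl readily, and the acetic acid buffer keeps the medium non-basic so that the flavanone should not open to the 2'-hydroxychalcone by retro-oxa-Michael reaction, which would racemize C2.

**Compound list**

1 | 2,4-dihydroxybenzaldehyde | O=Cc1ccc(O)cc1O | starting material
2 | 2-hydroxy-4-(triisopropylsilyloxy)benzaldehyde | O=Cc1ccc(O[Si](C(C)C)(C(C)C)C(C)C)cc1O | intermediate
3 | 4-hydroxybenzaldehyde | O=Cc1ccc(O)cc1 | starting material
4 | geranyl bromide, (2E)-1-bromo-3,7-dimethylocta-2,6-diene | CC(C)=CCC/C(C)=C/CBr | starting material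
5 | 4-(geranyloxy)benzaldehyde, 4-{[(2E)-3,7-dimethylocta-2,6-dien-1-yl]oxy}benzaldehyde | CC(C)=CCC/C(C)=C/COc1ccc(C=O)cc1 | intermediate
6 | 1-(geranyloxy)-4-vinylbenzene | CC(C)=CCC/C(C)=C/COc1ccc(C=C)cc1 | intermediate
7 | trimethyl orthoformate | COC(OC)OC | starting material
8 | 2-(dimethoxymethyl)-5-(triisopropylsilyloxy)phenol (formed in the flask, not isolated) | COC(OC)c1ccc(O[Si](C(C)C)(C(C)C)C(C)C)cc1O | intermediate
9 | (6E)-6-(methoxymethylidene)-3-(triisopropylsilyloxy)cyclohexa-2,4-dien-1-one, present under the acid as its O-protonated oxocarbenium form (formed in the flask, not isolated) | CO/C=C1\C=CC(O[Si](C(C)C)(C(C)C)C(C)C)=CC1=O | intermediate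
10 | (2S,4S)-2-[4-(geranyloxy)phenyl]-4-methoxy-7-(triisopropylsilyloxy)chroman (2,4-cis) | CC(C)=CCC/C(C)=C/COc1ccc([C@@H]2C[C@H](OC)c3ccc(O[Si](C(C)C)(C(C)C)C(C)C)cc3O2)cc1 | intermediate
11 | (2S)-2-[4-(geranyloxy)phenyl]-7-(triisopropylsilyloxy)chroman-4-ol, mixture of C4 epimers | CC(C)=CCC/C(C)=C/COc1ccc([C@@H]2CC(O)c3ccc(O[Si](C(C)C)(C(C)C)C(C)C)cc3O2)cc1 | intermediate
12 | (2S)-2-[4-(geranyloxy)phenyl]-7-(triisopropylsilyloxy)chroman-4-one | CC(C)=CCC/C(C)=C/COc1ccc([C@@H]2CC(=O)c3ccc(O[Si](C(C)C)(C(C)C)C(C)C)cc3O2)cc1 | intermediate
13 | (2S)-2-[4-(geranyloxy)phenyl]-7-hydroxychroman-4-one (CNP0302343.1) | CC(C)=CCC/C(C)=C/COc1ccc([C@@H]2CC(=O)c3ccc(O)cc3O2)cc1 | target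

**Step count**

Total steps: 7. Longest linear sequence: 6 (steps 2, 3, 4, 5, 6, 7 from 4-hydroxybenzaldehyde).

**Steps most likely to fail**

1. Step 4 (proposed new method). The ion pair may discriminate the two faces poorly, so that C2 is formed with low enantiomeric purity. The styrene may also oligomerize cationically, and the acid may ionize or cyclize the geranyl ether. The fallback uses known chemistry, sets out from geranyl bromide 4 and comes back to the route at 12. O-Alkylation of commercial 4-hydroxyphenylboronic acid pinacol ester with 4 (K2CO3, DMF) would give 2-[4-(geranyloxy)phenyl]-4,4,5,5-tetramethyl-1,3,2-dioxaborolane F1. Silylation of commercial 7-hydroxychromen-4-one (TIPSCl, imidazole, CH2Cl2) would give 7-(triisopropylsilyloxy)chromen-4-one F2. A rhodium-catalysed asymmetric 1,4-addition of F1 to F2 (Hayashi–Miyaura reaction; [Rh(OH)(cod)]2 with a chiral bisphosphine or diene ligand of the enantiomer that delivers the 2S product, dioxane/H2O) would then form the C2–C1' bond and the C2 stereocentre directly. This gives flavanone 12 and makes steps 4 to 6 unnecessary.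

2. Step 5. Under the acid, the C4 cation may lose a proton to give the flav-3-ene, may alkylate the electron-rich ring A of a second molecule, or the C2–O1 bond may open and close again with epimerization at C2. The fallback sets out from 10 and comes back at 12 without any acid. DDQ in CH2Cl2/pH 7 phosphate buffer would abstract hydride from the doubly activated C4–H of the benzylic methyl ether. Water would capture the oxocarbenium ion, and loss of methanol from the hemiketal would give ketone 12 in one operation, which also replaces step 6. This fallback makes no new compound (F0).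

3. Step 7. Fluoride that is not fully buffered may act as a base and open the flavanone to the 2'-hydroxychalcone. Reclosure would then erode the configuration at C2. The fallback removes the silyl group before the ketone exists, setting out from 11 and coming back at 13. TBAF/AcOH in THF would desilylate 11 to (2S)-2-[4-(geranyloxy)phenyl]chromane-4,7-diol F3, in which C2 has no retro-Michael pathway. Oxidation of this para-hydroxybenzylic alcohol with DDQ in dioxane at rt would then give the target 13 directly under neutral conditions.

**Further compounds**

F1 | step 4 | 2-[4-(geranyloxy)phenyl]-4,4,5,5-tetramethyl-1,3,2-dioxaborolane | CC(C)=CCC/C(C)=C/COc1ccc(B2OC(C)(C)C(C)(C)O2)cc1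
F2 | step 4 | 7-(triisopropylsilyloxy)-4H-chromen-4-one | O=c1ccoc2cc(O[Si](C(C)C)(C(C)C)C(C)C)ccc12
F0 | step 5 | none | none
F3 | step 7 | (2S)-2-[4-(geranyloxy)phenyl]chromane-4,7-diol, mixture of C4 epimers | CC(C)=CCC/C(C)=C/COc1ccc([C@@H]2CC(O)c3ccc(O)cc3O2)cc1
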